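## Retrosynthetic overview

1. Target ⇐ alkene triol: the C7–C8 oxirane is made last, by hydroxyl-directed exo-epoxidation.
2. Alkene triol ⇐ monocyclic α,β-epoxy-ketone aldehyde: the C4–C5 bond (ring A) is closed by SmI2 oxirane opening and intramolecular aldol; the C6–OH is what remains of that oxirane.
3. Side chain C2–C3–C4 ⇐ ring aldehyde + N-decenoyl phosphonoglycinate (Horner–Wadsworth–Emmons), then Rh–DuPhos hydrogenation for C3.
4. Ring B with C1 and C9 ⇐ benzoic acid, by whole-cell dioxygenase cis-dihydroxylation, which sets the first stereocentres.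
5. Ring order: ring B (from the arene) → ring A (bicyclisation) → oxirane.

Assumption: locants C1–C9 in the comments are those of the target's bicyclo[3.3.1]nonane core (C1 carbinol bridgehead, C3 N-bearing carbon, C9 ketone) and are kept for the monocyclic precursors; phosphonate 12 is made and used as a racemate whose single CH(P)(N) centre is destroyed in step 9.

## Route

Step 1
Reactants: 1 benzoic acid (fed as sodium benzoate)
Product: 2 (1S,2R)-1,2-dihydroxycyclohexa-3,5-diene-1-carboxylic acid (cis-diol)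
Conditions: resting cells of Ralstonia eutropha B9 (benzoate 1,2-dioxygenase, a Rieske non-haem iron dioxygenase; NADH recycled in the cells), air, sodium succinate, phosphate buffer pH 7, 30 °C; acidify, EtOAc
Reagents that add atoms: dioxygen, O=O
Why: Enzymatic arene cis-dihydroxylation adds O2 across the ipso/ortho bond on one enantiotopic face of the achiral arene, setting the quaternary carbinol C1 and the cis C9 carbinol in one catalytic step.

Step 2
Reactants: 2 (1S,2R)-1,2-dihydroxycyclohexa-3,5-diene-1-carboxylic acid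
Product: 3 methyl (1S,2R)-1,2-dihydroxycyclohexa-3,5-diene-1-carboxylate
Conditions: MeI, KHCO3, DMF, rt
Reagents that add atoms: iodomethane, CI
Why: SN2 O-alkylation of the carboxylate under bicarbonate buffering avoids the acid that would dehydrate the dienediol to a phenol.

Step 3
Reactants: 3 methyl (1S,2R)-1,2-dihydroxycyclohexa-3,5-diene-1-carboxylate
Product: 4 methyl (1S,2R)-1,2-bis(triethylsilyloxy)cyclohexa-3,5-diene-1-carboxylate
Conditions: TESOTf, 2,6-lutidine, CH2Cl2, −78 → 0 °C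
Reagents that add atoms: triethylsilyl trifluoromethanesulfonate, CC[Si](CC)(CC)OS(=O)(=O)C(F)(F)F
Why: Silyl triflate silylation is strong enough for the tertiary α-hydroxy ester and is done before any oxirane is present, since a Lewis-acidic triflate could trigger SN2' migration of a vinyl oxirane.

Step 4
Reactants: 4 methyl (1S,2R)-1,2-bis(triethylsilyloxy)cyclohexa-3,5-diene-1-carboxylate
Product: 5 [(1R,6R)-1,6-bis(triethylsilyloxy)cyclohexa-2,4-dien-1-yl]methanol
Conditions: DIBAL-H, CH2Cl2, −78 → 0 °C; Rochelle salt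
Reagents that add atoms: none
Why: Hydride reduction of the ester to the primary alcohol; silyl ethers and the diene are inert, and the descriptor at C1 changes only through CIP priorities.

Step 5
Reactants: 5 [(1R,6R)-1,6-bis(triethylsilyloxy)cyclohexa-2,4-dien-1-yl]methanol
Product: 6 (1S,6R)-1,6-bis(triethylsilyloxy)cyclohexa-2,4-diene-1-carbaldehyde
Conditions: Dess–Martin periodinane, pyridine, CH2Cl2, 0 °C → rt
Reagents that add atoms: none
Why: Dess–Martin oxidation gives an aldehyde that cannot enolise because its α-carbon is quaternary.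

Step 6
Reactants: 7 (E)-dec-2-enoic acid
Product: 9 (E)-dec-2-enamide, via (E)-dec-2-enoyl chloride 8 (not isolated)
Conditions: (COCl)2, cat. DMF, CH2Cl2, 0 °C → rt; concentrate; NH3 (0.5 M in dioxane), 0 °C
Reagents that add atoms: ammonia, N; oxalyl chloride, O=C(Cl)C(Cl)=O (Cl of intermediate 8 only)
Why: Acid chloride formation followed by ammonolysis (acyl substitution) gives the primary amide without touching the E-olefin.

Step 7
Reactants: 10 trimethyl phosphonoacetate
Product: 11 trimethyl diazophosphonoacetate (methyl 2-diazo-2-(dimethoxyphosphoryl)acetate)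
Conditions: p-ABSA, Et3N, MeCN, 0 °C → rt
Reagents that add atoms: 4-acetamidobenzenesulfonyl azide, CC(=O)Nc1ccc(cc1)S(=O)(=O)N=[N+]=[N-]
Why: Regitz diazo transfer onto the doubly activated methylene.

Step 8
Reactants: 9 (E)-dec-2-enamide; 11 trimethyl diazophosphonoacetate
Product: 12 methyl 2-[(E)-dec-2-enoylamino]-2-(dimethoxyphosphoryl)acetate (racemic)
Conditions: Rh2(OAc)4 (2 mol%), toluene, 80 °C
Reagents that add atoms: none
Why: Rh(II)-carbenoid N–H insertion into the primary amide gives the N-acyl phosphonoglycinate; the electron-poor enoyl C=C is not cyclopropanated by the electrophilic carbenoid.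

Step 9
Reactants: 6 (1S,6R)-1,6-bis(triethylsilyloxy)cyclohexa-2,4-diene-1-carbaldehyde; 12 methyl 2-[(E)-dec-2-enoylamino]-2-(dimethoxyphosphoryl)acetate
Product: 13 methyl (Z)-3-[(1R,6R)-1,6-bis(triethylsilyloxy)cyclohexa-2,4-dien-1-yl]-2-[(E)-dec-2-enoylamino]prop-2-enoate
Conditions: DBU, CH2Cl2, 0 °C → rt
Reagents that add atoms: none
Why: Horner–Wadsworth–Emmons olefination of the non-enolisable aldehyde gives the (Z)-dehydroamino ester, creating the C2–C3 bond with the final N-acyl group already in place.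

Step 10
Reactants: 13 methyl (Z)-3-[(1R,6R)-1,6-bis(triethylsilyloxy)cyclohexa-2,4-dien-1-yl]-2-[(E)-dec-2-enoylamino]prop-2-enoate
Product: 14 methyl (Z)-2-[(E)-dec-2-enoylamino]-3-[(1R,6R)-6-hydroxy-1-(triethylsilyloxy)cyclohexa-2,4-dien-1-yl]prop-2-enoate
Conditions: HF·pyridine, excess pyridine, THF, 0 °C
Reagents that add atoms: none
Why: Sterically controlled fluoride desilylation removes the secondary allylic silyl ether at C9 much faster than the tertiary one at C1.

Step 11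
Reactants: 14 methyl (Z)-2-[(E)-dec-2-enoylamino]-3-[(1R,6R)-6-hydroxy-1-(triethylsilyloxy)cyclohexa-2,4-dien-1-yl]prop-2-enoate
Product: 15 methyl (Z)-2-[(E)-dec-2-enoylamino]-3-[(1R,4R,5R,6S)-5-hydroxy-4-(triethylsilyloxy)-7-oxabicyclo[4.1.0]hept-2-en-4-yl]prop-2-enoate (oxirane cis to both oxygen substituents)
Conditions: mCPBA (1.05 equiv), NaHCO3, CH2Cl2, 0 °C
Reagents that add atoms: 3-chloroperoxybenzoic acid, OOC(=O)c1cccc(Cl)c1
Why: Henbest hydroxyl-directed epoxidation delivers oxygen to the only alkene allylic to the free C9–OH (C5=C6) on the OH face, setting C5 and C6; the captodative and enoyl olefins are too electron-poor to react.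

Step 12
Reactants: 15 methyl (Z)-2-[(E)-dec-2-enoylamino]-3-[(1R,4R,5R,6S)-5-hydroxy-4-(triethylsilyloxy)-7-oxabicyclo[4.1.0]hept-2-en-4-yl]prop-2-enoate
Product: 16 methyl (2S)-2-[(E)-dec-2-enoylamino]-3-[(1R,4S,5R,6S)-5-hydroxy-4-(triethylsilyloxy)-7-oxabicyclo[4.1.0]hept-2-en-4-yl]propanoate
Conditions: [Rh(cod)((S,S)-Et-DuPhos)]OTf (2 mol%), H2 (4 bar), degassed CH2Cl2, rt
Reagents that add atoms: none
Why: Rh–bisphosphine asymmetric hydrogenation of the dehydroamino ester sets (S)-C3 under catalyst control through the amide-O/olefin chelate; the non-chelating ring alkene and enoyl C=C are not reduced.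

Step 13
Reactants: 16 methyl (2S)-2-[(E)-dec-2-enoylamino]-3-[(1R,4S,5R,6S)-5-hydroxy-4-(triethylsilyloxy)-7-oxabicyclo[4.1.0]hept-2-en-4-yl]propanoate
Product: 17 (E)-N-[(2S)-1-hydroxy-3-[(1R,4S,5R,6S)-5-hydroxy-4-(triethylsilyloxy)-7-oxabicyclo[4.1.0]hept-2-en-4-yl]propan-2-yl]dec-2-enamide
Conditions: LiBH4, THF, 0 °C
Reagents that add atoms: none
Why: Chemoselective borohydride reduction of the α-amido ester to the primary alcohol leaves amide, oxirane and silyl ether intact at 0 °C and does not epimerise C3.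

Step 14
Reactants: 17 (E)-N-[(2S)-1-hydroxy-3-[(1R,4S,5R,6S)-5-hydroxy-4-(triethylsilyloxy)-7-oxabicyclo[4.1.0]hept-2-en-4-yl]propan-2-yl]dec-2-enamide
Product: 18 (E)-N-[(2S)-1-oxo-3-[(1R,3S,6R)-2-oxo-3-(triethylsilyloxy)-7-oxabicyclo[4.1.0]hept-4-en-3-yl]propan-2-yl]dec-2-enamide
Conditions: (COCl)2, DMSO, CH2Cl2, −78 °C; then iPr2NEt, −78 → −20 °C; used crude
Reagents that add atoms: none
Why: In this double Swern oxidation both hydroxyls are converted to alkoxysulfonium salts before base is added, so no hydroxy-aldehyde (lactol) can be over-oxidised, and the α-amido aldehyde is formed cold without epimerisation.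

Step 15
Reactants: 18 (E)-N-[(2S)-1-oxo-3-[(1R,3S,6R)-2-oxo-3-(triethylsilyloxy)-7-oxabicyclo[4.1.0]hept-4-en-3-yl]propan-2-yl]dec-2-enamide
Product: 20 (E)-N-[(1S,3S,4R,5R,6R)-4,6-dihydroxy-9-oxo-1-(triethylsilyloxy)bicyclo[3.3.1]non-7-en-3-yl]dec-2-enamide, via bis(diiodosamarium) C9-enolate/C6-alkoxide 19 (not isolated)
Conditions: SmI2 (2.2 equiv, 0.1 M in THF), THF, −78 °C; sat. NH4Cl
Reagents that add atoms: samarium(II) iodide, I[Sm]I (Sm and I of intermediate 19 only)
Why: Ketyl-initiated opening of the α,β-epoxy ketone gives the Sm(III) enolate regiospecifically at C5 and keeps the C6 oxygen with its configuration. The enolate then closes ring A by an intramolecular Reformatsky-type aldol from the tether face, which fixes C5, with a Sm chelate between the C9 and aldehyde oxygens placing the C4–OH syn to C9=O (exo) and the amide equatorial.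

Step 16
Reactants: 20 (E)-N-[(1S,3S,4R,5R,6R)-4,6-dihydroxy-9-oxo-1-(triethylsilyloxy)bicyclo[3.3.1]non-7-en-3-yl]dec-2-enamide
Product: 21 (E)-N-[(1S,3S,4R,5R,6R)-1,4,6-trihydroxy-9-oxobicyclo[3.3.1]non-7-en-3-yl]dec-2-enamide
Conditions: HF·pyridine, pyridine, THF, 0 °C → rt
Reagents that add atoms: none
Why: Buffered fluoride desilylation frees the tertiary C1–OH before the oxirane exists, under conditions too mild for retro-aldol of the β-hydroxy ketones.

Step 17
Reactants: 21 (E)-N-[(1S,3S,4R,5R,6R)-1,4,6-trihydroxy-9-oxobicyclo[3.3.1]non-7-en-3-yl]dec-2-enamide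
Product: 22 target
Conditions: VO(acac)2 (5 mol%), t-BuOOH (1.5 equiv), CH2Cl2, 0 °C → rt
Reagents that add atoms: tert-butyl hydroperoxide, CC(C)(C)OO
Why: Vanadium-catalysed hydroxyl-directed epoxidation delivers oxygen to C7=C8 syn to the flanking allylic C6–OH and C1–OH, which is also the open exo face, setting C7 and C8; the enoyl olefin and the ketone are untouched.

## Compound list

1 | benzoic acid | OC(=O)c1ccccc1 | starting material
2 | (1S,2R)-1,2-dihydroxycyclohexa-3,5-diene-1-carboxylic acid | OC(=O)[C@@]1(O)[C@H](O)C=CC=C1 | intermediate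
3 | methyl (1S,2R)-1,2-dihydroxycyclohexa-3,5-diene-1-carboxylate | COC(=O)[C@@]1(O)[C@H](O)C=CC=C1 | intermediate
4 | methyl (1S,2R)-1,2-bis(triethylsilyloxy)cyclohexa-3,5-diene-1-carboxylate | COC(=O)[C@@]1(O[Si](CC)(CC)CC)[C@H](O[Si](CC)(CC)CC)C=CC=C1 | intermediate
5 | [(1R,6R)-1,6-bis(triethylsilyloxy)cyclohexa-2,4-dien-1-yl]methanol | OC[C@@]1(O[Si](CC)(CC)CC)[C@H](O[Si](CC)(CC)CC)C=CC=C1 | intermediate
6 | (1S,6R)-1,6-bis(triethylsilyloxy)cyclohexa-2,4-diene-1-carbaldehyde | O=C[C@@]1(O[Si](CC)(CC)CC)[C@H](O[Si](CC)(CC)CC)C=CC=C1 | intermediate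
7 | (E)-dec-2-enoic acid | CCCCCCC/C=C/C(O)=O | starting material
8 | (E)-dec-2-enoyl chloride | CCCCCCC/C=C/C(Cl)=O | intermediate (not isolated)
9 | (E)-dec-2-enamide | CCCCCCC/C=C/C(N)=O | intermediate
10 | trimethyl phosphonoacetate | COC(=O)CP(=O)(OC)OC | starting material
11 | trimethyl diazophosphonoacetate | COC(=O)C(=[N+]=[N-])P(=O)(OC)OC | intermediate
12 | methyl 2-[(E)-dec-2-enoylamino]-2-(dimethoxyphosphoryl)acetate (racemic) | CCCCCCC/C=C/C(=O)NC(C(=O)OC)P(=O)(OC)OC | intermediate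
13 | methyl (Z)-3-[(1R,6R)-1,6-bis(triethylsilyloxy)cyclohexa-2,4-dien-1-yl]-2-[(E)-dec-2-enoylamino]prop-2-enoate | CCCCCCC/C=C/C(=O)N/C(C(=O)OC)=C\[C@@]1(O[Si](CC)(CC)CC)[C@H](O[Si](CC)(CC)CC)C=CC=C1 | intermediate
14 | methyl (Z)-2-[(E)-dec-2-enoylamino]-3-[(1R,6R)-6-hydroxy-1-(triethylsilyloxy)cyclohexa-2,4-dien-1-yl]prop-2-enoate | CCCCCCC/C=C/C(=O)N/C(C(=O)OC)=C\[C@@]1(O[Si](CC)(CC)CC)[C@H](O)C=CC=C1 | intermediate
15 | methyl (Z)-2-[(E)-dec-2-enoylamino]-3-[(1R,4R,5R,6S)-5-hydroxy-4-(triethylsilyloxy)-7-oxabicyclo[4.1.0]hept-2-en-4-yl]prop-2-enoate | CCCCCCC/C=C/C(=O)N/C(C(=O)OC)=C\[C@@]1(O[Si](CC)(CC)CC)[C@H](O)[C@@H]2O[C@@H]2C=C1 | intermediate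
16 | methyl (2S)-2-[(E)-dec-2-enoylamino]-3-[(1R,4S,5R,6S)-5-hydroxy-4-(triethylsilyloxy)-7-oxabicyclo[4.1.0]hept-2-en-4-yl]propanoate | CCCCCCC/C=C/C(=O)N[C@H](C(=O)OC)C[C@@]1(O[Si](CC)(CC)CC)[C@H](O)[C@@H]2O[C@@H]2C=C1 | intermediate
17 | (E)-N-[(2S)-1-hydroxy-3-[(1R,4S,5R,6S)-5-hydroxy-4-(triethylsilyloxy)-7-oxabicyclo[4.1.0]hept-2-en-4-yl]propan-2-yl]dec-2-enamide | CCCCCCC/C=C/C(=O)N[C@H](CO)C[C@@]1(O[Si](CC)(CC)CC)[C@H](O)[C@@H]2O[C@@H]2C=C1 | intermediate
18 | (E)-N-[(2S)-1-oxo-3-[(1R,3S,6R)-2-oxo-3-(triethylsilyloxy)-7-oxabicyclo[4.1.0]hept-4-en-3-yl]propan-2-yl]dec-2-enamide | CCCCCCC/C=C/C(=O)N[C@H](C=O)C[C@@]1(O[Si](CC)(CC)CC)C(=O)[C@@H]2O[C@@H]2C=C1 | intermediate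
19 | bis(diiodosamarium) enolate/alkoxide from 18 (C5=C9 enolate O–SmI2, C6 O–SmI2, aldehyde intact) | CCCCCCC/C=C/C(=O)N[C@H](C=O)C[C@@]1(O[Si](CC)(CC)CC)C(O[Sm](I)I)=C[C@H](O[Sm](I)I)C=C1 | intermediate (not isolated)
20 | (E)-N-[(1S,3S,4R,5R,6R)-4,6-dihydroxy-9-oxo-1-(triethylsilyloxy)bicyclo[3.3.1]non-7-en-3-yl]dec-2-enamide | CCCCCCC/C=C/C(=O)N[C@H]1C[C@@]2(O[Si](CC)(CC)CC)C(=O)[C@H]([C@H](O)C=C2)[C@H]1O | intermediate
21 | (E)-N-[(1S,3S,4R,5R,6R)-1,4,6-trihydroxy-9-oxobicyclo[3.3.1]non-7-en-3-yl]dec-2-enamide | CCCCCCC/C=C/C(=O)N[C@H]1C[C@@]2(O)C(=O)[C@H]([C@H](O)C=C2)[C@H]1O | intermediate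
22 | target | CCCCCCC/C=C/C(=O)N[C@H]1C[C@@]2(O)C(=O)[C@H]([C@H](O)[C@@H]3O[C@@H]32)[C@H]1O | target

## Step count and risks

Total steps: 17. Longest linear sequence: 14 (steps 1–5 and 9–17, from 1 to 22); the side branch to 12 is 3 steps (6–8).

The three steps most likely to fail:

Step 15 (SmI2 oxirane opening/aldol cascade). The enolate may be protonated or the aldol may give the wrong C4 epimer. Fallback, from 18 back to 20: the cascade is decoupled. SmI2 opening of 18 at −78 °C is quenched with TMSCl/Et3N and the resulting C9 trimethylsilyl enol ether/C6 trimethylsilyl ether aldehyde F1 is isolated. Ring A is then closed in a separate Lewis-acid Mukaiyama aldol (MgBr2·OEt2, CH2Cl2, −78 °C) to the C6-O-trimethylsilyl aldol F2, and citric acid/MeOH removes the silyl ether to give 20.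

Step 12 (asymmetric hydrogenation of a β-quaternary enamide next to a vinyl oxirane). The catalyst may be slow or may touch the oxirane. Fallback, from 13 back to 16: C3 is set before the oxirane exists and without a metal that binds dienes. A chiral phosphoric acid (TRIP, the enantiomer giving (S)-C3) with Hantzsch ester in toluene reduces 13 through its N-acyl ketimine tautomer to the saturated (S)-amido ester bis-silyl ether F3. HF·pyridine then frees the C9 hydroxyl to give the dienol F4, and mCPBA epoxidation of F4 directed by that hydroxyl gives 16.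

Step 11 (mono-epoxidation of a polyene). Regio- or chemoselectivity may be poor in the presence of the enamide. Fallback, from 3 back to 15: the oxirane is introduced first, on the diol ester where only the alkene next to the secondary carbinol is activated and directed. mCPBA on 3 gives the syn-epoxy diol ester F5, which is bis-silylated without triflate (TESCl, imidazole, DMAP, DMF) to the bis-silyl epoxy ester F6. DIBAL-H reduction gives the epoxy alcohol F7, Dess–Martin oxidation gives the epoxy aldehyde F8, and olefination with 12 (DBU) gives the bis-silyl epoxy enamide F9. Selective removal of the secondary silyl ether (HF·pyridine) gives 15.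

## Further compounds

F1 | step 15 | (E)-N-[(2S)-1-oxo-3-[1-(triethylsilyloxy)-2,4-bis(trimethylsilyloxy)cyclohexa-2,5-dien-1-yl]propan-2-yl]dec-2-enamide (C9 silyl enol ether, C6 silyl ether, configurations as in 19) | CCCCCCC/C=C/C(=O)N[C@H](C=O)C[C@@]1(O[Si](CC)(CC)CC)C(O[Si](C)(C)C)=C[C@H](O[Si](C)(C)C)C=C1
F2 | step 15 | 6-O-trimethylsilyl ether of 20 | CCCCCCC/C=C/C(=O)N[C@H]1C[C@@]2(O[Si](CC)(CC)CC)C(=O)[C@H]([C@H](O[Si](C)(C)C)C=C2)[C@H]1O
F3 | step 12 | methyl (2S)-3-[(1S,6R)-1,6-bis(triethylsilyloxy)cyclohexa-2,4-dien-1-yl]-2-[(E)-dec-2-enoylamino]propanoate | CCCCCCC/C=C/C(=O)N[C@H](C(=O)OC)C[C@@]1(O[Si](CC)(CC)CC)[C@H](O[Si](CC)(CC)CC)C=CC=C1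
F4 | step 12 | methyl (2S)-2-[(E)-dec-2-enoylamino]-3-[(1S,6R)-6-hydroxy-1-(triethylsilyloxy)cyclohexa-2,4-dien-1-yl]propanoate | CCCCCCC/C=C/C(=O)N[C@H](C(=O)OC)C[C@@]1(O[Si](CC)(CC)CC)[C@H](O)C=CC=C1
F5 | step 11 | methyl (1R,4S,5R,6S)-4,5-dihydroxy-7-oxabicyclo[4.1.0]hept-2-ene-4-carboxylate | COC(=O)[C@@]1(O)[C@H](O)[C@@H]2O[C@@H]2C=C1
F6 | step 11 | methyl (1R,4S,5R,6R)-4,5-bis(triethylsilyloxy)-7-oxabicyclo[4.1.0]hept-2-ene-4-carboxylate | COC(=O)[C@@]1(O[Si](CC)(CC)CC)[C@H](O[Si](CC)(CC)CC)[C@@H]2O[C@@H]2C=C1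
F7 | step 11 | [(1R,4R,5R,6R)-4,5-bis(triethylsilyloxy)-7-oxabicyclo[4.1.0]hept-2-en-4-yl]methanol | OC[C@@]1(O[Si](CC)(CC)CC)[C@H](O[Si](CC)(CC)CC)[C@@H]2O[C@@H]2C=C1
F8 | step 11 | (1R,4S,5R,6R)-4,5-bis(triethylsilyloxy)-7-oxabicyclo[4.1.0]hept-2-ene-4-carbaldehyde | O=C[C@@]1(O[Si](CC)(CC)CC)[C@H](O[Si](CC)(CC)CC)[C@@H]2O[C@@H]2C=C1
F9 | step 11 | methyl (Z)-3-[(1R,4R,5R,6R)-4,5-bis(triethylsilyloxy)-7-oxabicyclo[4.1.0]hept-2-en-4-yl]-2-[(E)-dec-2-enoylamino]prop-2-enoate | CCCCCCC/C=C/C(=O)N/C(C(=O)OC)=C\[C@@]1(O[Si](CC)(CC)CC)[C@H](O[Si](CC)(CC)CC)[C@@H]2O[C@@H]2C=C1
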